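Everything rests on cutting the C4–C4a bond of ring A, the trimethoxybenzene ring (benzo[7]annulene numbering). Ring A has oxygen on the contiguous carbons C2, C3 and C4, hydrogen on C1 and the fusion atoms C4a/C9a shared with the seven-membered ring B, the pattern left by a 4-alkenyl-2,3-dimethoxycyclobutenone benzannulation. Precursor 25 is a cyclohept-2-enone that carries the squarate-derived cyclobutenone on its β-carbon and already holds the C7/C8/C9 stereotriad. On heating, the four-membered ring opens to a dienylketene that closes onto the enone α-carbon and enolizes, giving ring A as phenol 28 in one operation; the ring B ketone carbon (C5) later becomes the spiro carbon of dienone ring C.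

Key step: step 17

Remark (assumptions): the target is read as (7R,8S,9R), with the two methyl groups trans and the benzoate trans to the neighbouring methyl group. Centres that are erased later (cyclobutenone carbon of 25, carbinol carbon of 16–19, C5 of 31, C5 and the methoxy-bearing sp3 carbon of 36) are carried as mixtures. The vinylstannane is reached through a ketone-derived vinyl triflate, so that tin sits next to the silyloxy carbon without relying on the 1,2- versus 1,4-selectivity of a stannyl anion.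

Step 1
Reactants: 1 (R)-4-[(tert-butyldimethylsilyl)oxy]cyclopent-2-en-1-one
Product: 3 (R)-4-methylcyclopent-2-en-1-one, via conjugate adduct 2 (not isolated)
Conditions: Me2CuLi, Et2O, −78 °C; aq NH4Cl; then DBU, CH2Cl2, 0 °C
Reagents that add atoms: lithium dimethylcuprate, [Li+].C[Cu-]C
Why: Cuprate conjugate addition should occur anti to the silyloxy group, and the following E1cB elimination of silanol leaves the new methyl-bearing carbon as the only stereocentre, fixed as R by the starting silyl ether.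

Step 2
Reactants: 3 (R)-4-methylcyclopent-2-en-1-one
Product: 4 {[(3S,4R)-3,4-dimethylcyclopent-1-en-1-yl]oxy}trimethylsilane
Conditions: Me2CuLi, Me3SiCl, Et3N, THF, −78 °C
Reagents that add atoms: lithium dimethylcuprate, [Li+].C[Cu-]C; chlorotrimethylsilane, C[Si](C)(C)Cl
Why: Silyl chloride-accelerated cuprate conjugate addition should deliver the second methyl group anti to the existing one (trans-3,4) and trap the enolate regiospecifically as the silyl enol ether.

Step 3
Reactants: 4 {[(3S,4R)-3,4-dimethylcyclopent-1-en-1-yl]oxy}trimethylsilane; 5 dichloroacetyl chloride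
Product: 7 7,7-dichloro-3,4-dimethyl-1-[(trimethylsilyl)oxy]bicyclo[3.2.0]heptan-6-one, via dichloroketene 6 (not isolated)
Conditions: Et3N, hexanes, rt (5 added slowly)
Reagents that add atoms: none
Why: Ketene–alkene [2+2] cycloaddition of amine-generated dichloroketene joins the ketene carbonyl carbon to the enol ether β-carbon, the amine route being chosen because zinc halide from a reductive ketene generation would cleave the silyl enol ether; the ring-fusion centres formed are erased in step 4.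

Step 4
Reactants: 7 7,7-dichloro-3,4-dimethyl-1-[(trimethylsilyl)oxy]bicyclo[3.2.0]heptan-6-one
Product: 9 (5R,6R)-5,6-dimethylcycloheptane-1,3-dione, via dechlorinated cyclobutanone 8 (not isolated)
Conditions: Fe powder, AcOH, i-PrOH/H2O, rt
Reagents that add atoms: none
Why: Reductive dechlorination followed by desilylative retro-aldol cleavage of the ring-fusion bond (two-carbon ring expansion) should give the C2-symmetric 1,3-dione in which only the two methyl-bearing stereocentres remain.

Step 5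
Reactants: 9 (5R,6R)-5,6-dimethylcycloheptane-1,3-dione
Product: 10 (5R,6R)-5,6-dimethyl-3-(2-methylpropoxy)cyclohept-2-en-1-one
Conditions: i-BuOH, TsOH·H2O (cat), toluene, reflux, Dean–Stark
Reagents that add atoms: 2-methylpropan-1-ol, CC(C)CO
Why: Acid-catalysed enol etherification with azeotropic removal of water gives a single vinylogous ester because the two carbonyl groups are equivalent by C2 symmetry.

Step 6
Reactants: 10 (5R,6R)-5,6-dimethyl-3-(2-methylpropoxy)cyclohept-2-en-1-one
Product: 12 (5R,6R)-5,6-dimethylcyclohept-2-en-1-one, via allylic alcohol 11 (not isolated)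
Conditions: i-Bu2AlH, CH2Cl2, −78 °C; then 1 M aq HCl, rt
Reagents that add atoms: none
Why: Stork–Danheiser transposition (1,2-hydride addition to the vinylogous ester, then acid hydrolysis of the enol ether with loss of water) should give the enone, again a single compound by symmetry.

Step 7
Reactants: 12 (5R,6R)-5,6-dimethylcyclohept-2-en-1-one
Product: 13 (5R,6S,7R)-7-hydroxy-5,6-dimethylcyclohept-2-en-1-one
Conditions: NaN(SiMe3)2, THF, −78 °C; 2-(phenylsulfonyl)-3-phenyloxaziridine, −78 °C; aq NH4Cl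
Reagents that add atoms: 2-(phenylsulfonyl)-3-phenyloxaziridine, O=S(=O)(N1OC1c1ccccc1)c1ccccc1
Why: Enolate hydroxylation of the kinetic cross-conjugated α'-enolate by the N-sulfonyloxaziridine should occur anti to the adjacent C6 methyl group, setting the carbinol centre trans to it, which is also the more stable arrangement if the α-centre equilibrates.

Step 8
Reactants: 13 (5R,6S,7R)-7-hydroxy-5,6-dimethylcyclohept-2-en-1-one
Product: 14 (5R,6S,7R)-7-[(tert-butyldimethylsilyl)oxy]-5,6-dimethylcyclohept-2-en-1-one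
Conditions: t-BuMe2SiOTf, 2,6-lutidine, CH2Cl2, −78 to 0 °C
Reagents that add atoms: tert-butyldimethylsilyl trifluoromethanesulfonate, CC(C)(C)[Si](C)(C)OS(=O)(=O)C(F)(F)F
Why: O-Silylation with the silyl triflate and a hindered pyridine base protects the α-hydroxy ketone under conditions too weakly basic to epimerize it.

Step 9
Reactants: 14 (5R,6S,7R)-7-[(tert-butyldimethylsilyl)oxy]-5,6-dimethylcyclohept-2-en-1-one
Product: 16 (2R,3S,4R)-2-[(tert-butyldimethylsilyl)oxy]-6-hydroxy-3,4-dimethylcycloheptan-1-one, via β-boryl ketone 15 (not isolated)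
Conditions: B2pin2, CuCl (5 mol %), NaOt-Bu (10 mol %), DPEphos (5 mol %), MeOH, THF, rt; then NaBO3·4H2O, THF/H2O, rt
Reagents that add atoms: sodium perborate, [Na+].[Na+].O[B-]1(O)OO[B-](O)(O)OO1
Why: Copper-catalysed conjugate borylation of the enone followed by oxidative C–B to C–O conversion should give the β-hydroxy ketone, whose new carbinol centre is immaterial because it is oxidized in step 12.

Step 10
Reactants: 16 (2R,3S,4R)-2-[(tert-butyldimethylsilyl)oxy]-6-hydroxy-3,4-dimethylcycloheptan-1-one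
Product: 17 (2R,3S,4R)-2-[(tert-butyldimethylsilyl)oxy]-3,4-dimethyl-6-[(triethylsilyl)oxy]cycloheptan-1-one
Conditions: Et3SiCl, imidazole, CH2Cl2, 0 °C to rt
Reagents that add atoms: chlorotriethylsilane, CC[Si](Cl)(CC)CC
Why: Imidazole-mediated silylation gives a triethylsilyl ether that can later be cleaved in the presence of the tert-butyldimethylsilyl ether.

Step 11
Reactants: 17 (2R,3S,4R)-2-[(tert-butyldimethylsilyl)oxy]-3,4-dimethyl-6-[(triethylsilyl)oxy]cycloheptan-1-one
Product: 19 (5R,6S,7R)-7-[(tert-butyldimethylsilyl)oxy]-3-hydroxy-5,6-dimethylcyclohept-1-en-1-yl trifluoromethanesulfonate, via silyl-protected vinyl triflate 18 (not isolated)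
Conditions: KN(SiMe3)2, THF, −78 °C; PhNTf2, −78 to −40 °C; aq NH4Cl; then PPTS, MeOH/CH2Cl2, 0 °C
Reagents that add atoms: N-phenylbis(trifluoromethanesulfonimide), O=S(=O)(N(c1ccccc1)S(=O)(=O)C(F)(F)F)C(F)(F)F
Why: Kinetic enolization should take place at the CH2 group and not at the silyloxy-bearing methine, so enolate O-triflation fixes the vinyl triflate carbon next to the silyloxy stereocentre, and mild acid methanolysis then removes only the more labile triethylsilyl ether.

Step 12
Reactants: 19 (5R,6S,7R)-7-[(tert-butyldimethylsilyl)oxy]-3-hydroxy-5,6-dimethylcyclohept-1-en-1-yl trifluoromethanesulfonate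
Product: 20 (5R,6S,7R)-7-[(tert-butyldimethylsilyl)oxy]-5,6-dimethyl-3-oxocyclohept-1-en-1-yl trifluoromethanesulfonate
Conditions: Dess–Martin periodinane, NaHCO3, CH2Cl2, rt
Reagents that add atoms: none
Why: Dess–Martin oxidation of the secondary allylic alcohol gives the β-triflyloxy enone under buffered conditions that do not deprotonate the γ-stereocentre.

Step 13
Reactants: 20 (5R,6S,7R)-7-[(tert-butyldimethylsilyl)oxy]-5,6-dimethyl-3-oxocyclohept-1-en-1-yl trifluoromethanesulfonate
Product: 21 (4R,5S,6R)-4-[(tert-butyldimethylsilyl)oxy]-5,6-dimethyl-3-(trimethylstannyl)cyclohept-2-en-1-one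
Conditions: Me3SnSnMe3, Pd(PPh3)4 (5 mol %), LiCl, THF, 60 °C
Reagents that add atoms: hexamethylditin, C[Sn](C)(C)[Sn](C)(C)C
Why: Palladium-catalysed stannylation of a vinyl triflate with a distannane (Stille-type coupling) replaces triflate by tin at the same carbon, so the regiochemistry fixed in step 11 is retained.

Step 14
Reactants: 22 dimethyl squarate
Product: 23 4-hydroxy-2,3-dimethoxycyclobut-2-en-1-one
Conditions: LiAlH(Ot-Bu)3, THF, −78 to −40 °C; aq NH4Cl
Reagents that add atoms: none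
Why: Carbonyl reduction by the bulky alkoxyaluminium hydride at low temperature should stop after one hydride transfer at the 4-hydroxycyclobutenone.

Step 15
Reactants: 23 4-hydroxy-2,3-dimethoxycyclobut-2-en-1-one
Product: 24 4-chloro-2,3-dimethoxycyclobut-2-en-1-one
Conditions: PPh3, CCl4, CH2Cl2, 0 °C to rt; used at once
Reagents that add atoms: tetrachloromethane, ClC(Cl)(Cl)Cl
Why: Appel chlorination replaces the allylic α-keto hydroxyl by chloride through SN2 attack on an alkoxyphosphonium ion under neutral conditions that avoid ionization of this acid-sensitive system.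

Step 16
Reactants: 21 (4R,5S,6R)-4-[(tert-butyldimethylsilyl)oxy]-5,6-dimethyl-3-(trimethylstannyl)cyclohept-2-en-1-one; 24 4-chloro-2,3-dimethoxycyclobut-2-en-1-one
Product: 25 (4R,5S,6R)-4-[(tert-butyldimethylsilyl)oxy]-3-(2,3-dimethoxy-4-oxocyclobut-2-en-1-yl)-5,6-dimethylcyclohept-2-en-1-one
Conditions: (PhCN)2PdCl2 (5 mol %), tris(2-furyl)phosphine (10 mol %), CuI (10 mol %), dioxane, rt
Reagents that add atoms: none
Why: Stille cross-coupling of a 4-chlorocyclobutenone (oxidative addition of zerovalent palladium to the allylic α-keto C–Cl bond) with the alkenylstannane, helped by CuI and the weakly donating phosphine, should form the sp2–sp3 bond at the cyclobutenone sp3 carbon below the temperature of ring opening.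

Step 17
Reactants: 25 (4R,5S,6R)-4-[(tert-butyldimethylsilyl)oxy]-3-(2,3-dimethoxy-4-oxocyclobut-2-en-1-yl)-5,6-dimethylcyclohept-2-en-1-one
Product: 28 (7R,8S,9R)-9-[(tert-butyldimethylsilyl)oxy]-4-hydroxy-2,3-dimethoxy-7,8-dimethyl-6,7,8,9-tetrahydro-5H-benzo[7]annulen-5-one, via dienylketene 26 (not isolated), via cyclohexadienone 27 (not isolated)
Conditions: toluene (0.01 M, degassed), 100 °C
Reagents that add atoms: none
Why: Thermal 4π-electrocyclic (conrotatory) opening of the cyclobutenone gives a dienylketene, and because this opening is reversible the isomer with the cycloheptenyl group rotated outward returns to 25 while the inward-rotated isomer is drained by cyclization. The ketene carbon then bonds to the enone α-carbon in a 6π-electrocyclic (disrotatory) closure that forms the six-membered carbocycle, and the resulting 2,4-cyclohexadienone, a β-dicarbonyl-type C–H acid, enolizes to the hydrogen-bonded phenol. The closest known reaction type is the thermal rearrangement of 4-alkenyl- and 4-arylcyclobut-2-enones to phenols. No stereocentre is created, and C7, C8 and C9 are untouched because no acid, base or metal is present. The selectivity needed is the regiochemistry of closure, which is fixed by connectivity since the ketene can reach only one alkene terminus, together with chemoselectivity against ketene dimerization, which high dilution should secure.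

Step 18
Reactants: 28 (7R,8S,9R)-9-[(tert-butyldimethylsilyl)oxy]-4-hydroxy-2,3-dimethoxy-7,8-dimethyl-6,7,8,9-tetrahydro-5H-benzo[7]annulen-5-one
Product: 29 (7R,8S,9R)-9-[(tert-butyldimethylsilyl)oxy]-2,3,4-trimethoxy-7,8-dimethyl-6,7,8,9-tetrahydro-5H-benzo[7]annulen-5-one
Conditions: MeI, K2CO3, acetone, 50 °C
Reagents that add atoms: iodomethane, CI
Why: Williamson O-methylation of the phenoxide completes the trimethoxyarene, the hydrogen bond to the ortho ketone only slowing the alkylation and the weak base leaving the ketone α-position alone.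

Step 19
Reactants: 29 (7R,8S,9R)-9-[(tert-butyldimethylsilyl)oxy]-2,3,4-trimethoxy-7,8-dimethyl-6,7,8,9-tetrahydro-5H-benzo[7]annulen-5-one
Product: 30 tert-butyl{[(7R,8S,9R)-2,3,4-trimethoxy-5-(methoxymethylidene)-7,8-dimethyl-6,7,8,9-tetrahydro-5H-benzo[7]annulen-9-yl]oxy}dimethylsilane
Conditions: Ph3P(CH2OMe)Cl, KOt-Bu, THF, 0 to 45 °C
Reagents that add atoms: (methoxymethyl)triphenylphosphonium chloride, COC[P+](c1ccccc1)(c1ccccc1)c1ccccc1.[Cl-]
Why: Wittig olefination with the non-stabilized methoxymethylene ylide should convert the ortho-substituted aryl ketone into the one-carbon-homologated enol ether.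

Step 20
Reactants: 30 tert-butyl{[(7R,8S,9R)-2,3,4-trimethoxy-5-(methoxymethylidene)-7,8-dimethyl-6,7,8,9-tetrahydro-5H-benzo[7]annulen-9-yl]oxy}dimethylsilane
Product: 31 (7R,8S,9R)-9-[(tert-butyldimethylsilyl)oxy]-2,3,4-trimethoxy-7,8-dimethyl-6,7,8,9-tetrahydro-5H-benzo[7]annulene-5-carbaldehyde
Conditions: TsOH·H2O (cat), acetone/H2O, rt
Reagents that add atoms: water, O
Why: Acid-catalysed enol ether hydrolysis (C-protonation to an oxocarbenium ion, then hemiacetal collapse) should give the aldehyde under conditions mild enough for the hindered benzylic silyl ether, and the configuration of the new C5 centre is immaterial because C5 becomes quaternary.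

Step 21
Reactants: 32 1,3-dimethoxypropan-2-one
Product: 33 4-(dimethylamino)-1,3-dimethoxybutan-2-one hydroiodide
Conditions: CH2=NMe2 I, MeCN, 60 °C (32 in excess)
Reagents that add atoms: dimethylmethyleneiminium iodide, C=[N+](C)C.[I-]
Why: Mannich reaction of the enol of the symmetrical ketone with the preformed iminium salt gives the β-aminoketone salt, a storable precursor of the α-methoxy vinyl ketone.

Step 22
Reactants: 31 (7R,8S,9R)-9-[(tert-butyldimethylsilyl)oxy]-2,3,4-trimethoxy-7,8-dimethyl-6,7,8,9-tetrahydro-5H-benzo[7]annulene-5-carbaldehyde; 33 4-(dimethylamino)-1,3-dimethoxybutan-2-one hydroiodide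
Product: 36 (7R,8S,9R)-9-[(tert-butyldimethylsilyl)oxy]-2,3,3',4,5'-pentamethoxy-7,8-dimethyl-6,7,8,9-tetrahydrospiro[benzo[7]annulene-5,1'-cyclohex[2]en]-4'-one, via vinyl ketone 34 (not isolated), via Michael adduct 35 (not isolated)
Conditions: KOH, EtOH, 0 to 50 °C
Reagents that add atoms: none
Why: Robinson annulation, in which the Mannich base loses dimethylamine to the vinyl ketone, the enolate of the α-aryl aldehyde adds to it in a Michael reaction that makes C5 quaternary, and aldol condensation of the methoxymethyl ketone onto the aldehyde closes the cyclohexenone, the centres formed at C5 and at the methoxy-bearing sp3 carbon being erased in step 23.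

Step 23
Reactants: 36 (7R,8S,9R)-9-[(tert-butyldimethylsilyl)oxy]-2,3,3',4,5'-pentamethoxy-7,8-dimethyl-6,7,8,9-tetrahydrospiro[benzo[7]annulene-5,1'-cyclohex[2]en]-4'-one
Product: 38 (7R,8S,9R)-9-[(tert-butyldimethylsilyl)oxy]-2,3,3',4,5'-pentamethoxy-7,8-dimethyl-6,7,8,9-tetrahydrospiro[benzo[7]annulene-5,1'-cyclohexa[2,5]dien]-4'-one, via silyl dienol ether 37 (not isolated)
Conditions: LiN(i-Pr)2, Me3SiCl, THF, −78 °C; then Pd(OAc)2, MeCN, rt
Reagents that add atoms: none
Why: Saegusa–Ito oxidation, in which deprotonation at the only enolizable position and silylation give the 2-silyloxydiene and Pd(OAc)2 then effects β-hydride elimination to the cross-conjugated dienone, should make C5 a non-stereogenic spiro centre.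

Step 24
Reactants: 38 (7R,8S,9R)-9-[(tert-butyldimethylsilyl)oxy]-2,3,3',4,5'-pentamethoxy-7,8-dimethyl-6,7,8,9-tetrahydrospiro[benzo[7]annulene-5,1'-cyclohexa[2,5]dien]-4'-one
Product: 39 (7R,8S,9R)-9-hydroxy-2,3,3',4,5'-pentamethoxy-7,8-dimethyl-6,7,8,9-tetrahydrospiro[benzo[7]annulene-5,1'-cyclohexa[2,5]dien]-4'-one
Conditions: HF·pyridine, pyridine, THF, 0 °C to rt
Reagents that add atoms: none
Why: Fluoride-mediated Si–O cleavage under buffered, weakly acidic conditions should free the benzylic alcohol without alkoxide conjugate addition to the dienone and without acid-induced dienone–phenol rearrangement.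

Step 25
Reactants: 39 (7R,8S,9R)-9-hydroxy-2,3,3',4,5'-pentamethoxy-7,8-dimethyl-6,7,8,9-tetrahydrospiro[benzo[7]annulene-5,1'-cyclohexa[2,5]dien]-4'-one
Product: 40 (7R,8S,9R)-2,3,3',4,5'-pentamethoxy-7,8-dimethyl-4'-oxo-6,7,8,9-tetrahydrospiro[benzo[7]annulene-5,1'-cyclohexa[2,5]dien]-9-yl benzoate
Conditions: BzCl, pyridine, DMAP (cat), CH2Cl2, 0 °C to rt
Reagents that add atoms: benzoyl chloride, O=C(Cl)c1ccccc1
Why: DMAP-catalysed acylation (nucleophilic catalysis through the N-benzoylpyridinium ion) esterifies the secondary benzylic alcohol with retention at C9 and gives the target.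

Compound list
1 | (R)-4-[(tert-butyldimethylsilyl)oxy]cyclopent-2-en-1-one | O=C1C=C[C@H](O[Si](C)(C)C(C)(C)C)C1 | starting material
2 | (3R,4R)-4-[(tert-butyldimethylsilyl)oxy]-3-methylcyclopentan-1-one (trans) | O=C1C[C@@H](C)[C@H](O[Si](C)(C)C(C)(C)C)C1 | intermediate
3 | (R)-4-methylcyclopent-2-en-1-one | O=C1C=C[C@H](C)C1 | intermediate
4 | {[(3S,4R)-3,4-dimethylcyclopent-1-en-1-yl]oxy}trimethylsilane (trans) | C[Si](C)(C)OC1=C[C@@H](C)[C@H](C)C1 | intermediate
5 | dichloroacetyl chloride | O=C(Cl)C(Cl)Cl | starting material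
6 | dichloroketene | O=C=C(Cl)Cl | intermediate
7 | 7,7-dichloro-3,4-dimethyl-1-[(trimethylsilyl)oxy]bicyclo[3.2.0]heptan-6-one (methyl centres as in 4, both cis ring-fusion isomers) | C[Si](C)(C)OC12C[C@@H](C)[C@H](C)C1C(=O)C2(Cl)Cl | intermediate
8 | 3,4-dimethyl-1-[(trimethylsilyl)oxy]bicyclo[3.2.0]heptan-6-one (methyl centres as in 4) | C[Si](C)(C)OC12C[C@@H](C)[C@H](C)C1C(=O)C2 | intermediate
9 | (5R,6R)-5,6-dimethylcycloheptane-1,3-dione | O=C1CC(=O)C[C@@H](C)[C@H](C)C1 | intermediate
10 | (5R,6R)-5,6-dimethyl-3-(2-methylpropoxy)cyclohept-2-en-1-one | O=C1C=C(OCC(C)C)C[C@@H](C)[C@H](C)C1 | intermediate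
11 | (5R,6R)-5,6-dimethyl-3-(2-methylpropoxy)cyclohept-2-en-1-ol (C1 epimers) | OC1C=C(OCC(C)C)C[C@@H](C)[C@H](C)C1 | intermediate
12 | (5R,6R)-5,6-dimethylcyclohept-2-en-1-one | O=C1C=CC[C@@H](C)[C@H](C)C1 | intermediate
13 | (5R,6S,7R)-7-hydroxy-5,6-dimethylcyclohept-2-en-1-one | O=C1C=CC[C@@H](C)[C@H](C)[C@H]1O | intermediate
14 | (5R,6S,7R)-7-[(tert-butyldimethylsilyl)oxy]-5,6-dimethylcyclohept-2-en-1-one | O=C1C=CC[C@@H](C)[C@H](C)[C@H]1O[Si](C)(C)C(C)(C)C | intermediate
15 | (2R,3S,4R)-2-[(tert-butyldimethylsilyl)oxy]-3,4-dimethyl-6-(4,4,5,5-tetramethyl-1,3,2-dioxaborolan-2-yl)cycloheptan-1-one (C6 epimers) | O=C1CC(B2OC(C)(C)C(C)(C)O2)C[C@@H](C)[C@H](C)[C@H]1O[Si](C)(C)C(C)(C)C | intermediate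
16 | (2R,3S,4R)-2-[(tert-butyldimethylsilyl)oxy]-6-hydroxy-3,4-dimethylcycloheptan-1-one (C6 epimers) | O=C1CC(O)C[C@@H](C)[C@H](C)[C@H]1O[Si](C)(C)C(C)(C)C | intermediate
17 | (2R,3S,4R)-2-[(tert-butyldimethylsilyl)oxy]-3,4-dimethyl-6-[(triethylsilyl)oxy]cycloheptan-1-one (C6 epimers) | O=C1CC(O[Si](CC)(CC)CC)C[C@@H](C)[C@H](C)[C@H]1O[Si](C)(C)C(C)(C)C | intermediate
18 | (5R,6S,7R)-7-[(tert-butyldimethylsilyl)oxy]-5,6-dimethyl-3-[(triethylsilyl)oxy]cyclohept-1-en-1-yl trifluoromethanesulfonate (C3 epimers) | CC[Si](CC)(CC)OC1C[C@@H](C)[C@H](C)[C@@H](O[Si](C)(C)C(C)(C)C)C(OS(=O)(=O)C(F)(F)F)=C1 | intermediate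
19 | (5R,6S,7R)-7-[(tert-butyldimethylsilyl)oxy]-3-hydroxy-5,6-dimethylcyclohept-1-en-1-yl trifluoromethanesulfonate (C3 epimers) | OC1C[C@@H](C)[C@H](C)[C@@H](O[Si](C)(C)C(C)(C)C)C(OS(=O)(=O)C(F)(F)F)=C1 | intermediate
20 | (5R,6S,7R)-7-[(tert-butyldimethylsilyl)oxy]-5,6-dimethyl-3-oxocyclohept-1-en-1-yl trifluoromethanesulfonate | O=C1C[C@@H](C)[C@H](C)[C@@H](O[Si](C)(C)C(C)(C)C)C(OS(=O)(=O)C(F)(F)F)=C1 | intermediate
21 | (4R,5S,6R)-4-[(tert-butyldimethylsilyl)oxy]-5,6-dimethyl-3-(trimethylstannyl)cyclohept-2-en-1-one | O=C1C[C@@H](C)[C@H](C)[C@@H](O[Si](C)(C)C(C)(C)C)C([Sn](C)(C)C)=C1 | intermediate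
22 | dimethyl squarate (3,4-dimethoxycyclobut-3-ene-1,2-dione) | COC1=C(OC)C(=O)C1=O | starting material
23 | 4-hydroxy-2,3-dimethoxycyclobut-2-en-1-one (racemic) | COC1=C(OC)C(O)C1=O | intermediate
24 | 4-chloro-2,3-dimethoxycyclobut-2-en-1-one (racemic) | COC1=C(OC)C(Cl)C1=O | intermediate
25 | (4R,5S,6R)-4-[(tert-butyldimethylsilyl)oxy]-3-(2,3-dimethoxy-4-oxocyclobut-2-en-1-yl)-5,6-dimethylcyclohept-2-en-1-one (both epimers at the cyclobutenone carbon) | O=C1C[C@@H](C)[C@H](C)[C@@H](O[Si](C)(C)C(C)(C)C)C(C2C(OC)=C(OC)C2=O)=C1 | intermediate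
26 | dienylketene: (4R,5S,6R)-4-[(tert-butyldimethylsilyl)oxy]-3-(2,3-dimethoxy-4-oxobuta-1,3-dien-1-yl)-5,6-dimethylcyclohept-2-en-1-one | O=C1C[C@@H](C)[C@H](C)[C@@H](O[Si](C)(C)C(C)(C)C)C(C=C(OC)C(OC)=C=O)=C1 | intermediate
27 | (7R,8S,9R)-9-[(tert-butyldimethylsilyl)oxy]-2,3-dimethoxy-7,8-dimethyl-6,7,8,9-tetrahydro-4aH-benzo[7]annulene-4,5-dione (keto tautomer of 28) | O=C1C[C@@H](C)[C@H](C)[C@@H](O[Si](C)(C)C(C)(C)C)C2=CC(OC)=C(OC)C(=O)C12 | intermediate
28 | (7R,8S,9R)-9-[(tert-butyldimethylsilyl)oxy]-4-hydroxy-2,3-dimethoxy-7,8-dimethyl-6,7,8,9-tetrahydro-5H-benzo[7]annulen-5-one | O=C1C[C@@H](C)[C@H](C)[C@@H](O[Si](C)(C)C(C)(C)C)c2cc(OC)c(OC)c(O)c21 | intermediate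
29 | (7R,8S,9R)-9-[(tert-butyldimethylsilyl)oxy]-2,3,4-trimethoxy-7,8-dimethyl-6,7,8,9-tetrahydro-5H-benzo[7]annulen-5-one | O=C1C[C@@H](C)[C@H](C)[C@@H](O[Si](C)(C)C(C)(C)C)c2cc(OC)c(OC)c(OC)c21 | intermediate
30 | tert-butyl{[(7R,8S,9R)-2,3,4-trimethoxy-5-(methoxymethylidene)-7,8-dimethyl-6,7,8,9-tetrahydro-5H-benzo[7]annulen-9-yl]oxy}dimethylsilane (E/Z mixture) | COC=C1C[C@@H](C)[C@H](C)[C@@H](O[Si](C)(C)C(C)(C)C)c2cc(OC)c(OC)c(OC)c21 | intermediate
31 | (7R,8S,9R)-9-[(tert-butyldimethylsilyl)oxy]-2,3,4-trimethoxy-7,8-dimethyl-6,7,8,9-tetrahydro-5H-benzo[7]annulene-5-carbaldehyde (C5 epimers) | O=CC1C[C@@H](C)[C@H](C)[C@@H](O[Si](C)(C)C(C)(C)C)c2cc(OC)c(OC)c(OC)c21 | intermediate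
32 | 1,3-dimethoxypropan-2-one | COCC(=O)COC | starting material
33 | 4-(dimethylamino)-1,3-dimethoxybutan-2-one hydroiodide (racemic) | COCC(=O)C(OC)C[NH+](C)C.[I-] | intermediate
34 | 1,3-dimethoxybut-3-en-2-one | C=C(OC)C(=O)COC | intermediate
35 | Michael adduct: (7R,8S,9R)-9-[(tert-butyldimethylsilyl)oxy]-5-(2,4-dimethoxy-3-oxobutyl)-2,3,4-trimethoxy-7,8-dimethyl-6,7,8,9-tetrahydro-5H-benzo[7]annulene-5-carbaldehyde (epimers) | O=CC1(CC(OC)C(=O)COC)C[C@@H](C)[C@H](C)[C@@H](O[Si](C)(C)C(C)(C)C)c2cc(OC)c(OC)c(OC)c21 | intermediate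
36 | (7R,8S,9R)-9-[(tert-butyldimethylsilyl)oxy]-2,3,3',4,5'-pentamethoxy-7,8-dimethyl-6,7,8,9-tetrahydrospiro[benzo[7]annulene-5,1'-cyclohex[2]en]-4'-one (epimers at C5 and C5') | COC1=CC2(CC(OC)C1=O)C[C@@H](C)[C@H](C)[C@@H](O[Si](C)(C)C(C)(C)C)c1cc(OC)c(OC)c(OC)c12 | intermediate
37 | silyl dienol ether of 36: 4'-[(trimethylsilyl)oxy]spiro[benzo[7]annulene-5,1'-cyclohexa[2,4]diene] with the substituents of 36 | COC1=CC2(CC(OC)=C1O[Si](C)(C)C)C[C@@H](C)[C@H](C)[C@@H](O[Si](C)(C)C(C)(C)C)c1cc(OC)c(OC)c(OC)c12 | intermediate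
38 | (7R,8S,9R)-9-[(tert-butyldimethylsilyl)oxy]-2,3,3',4,5'-pentamethoxy-7,8-dimethyl-6,7,8,9-tetrahydrospiro[benzo[7]annulene-5,1'-cyclohexa[2,5]dien]-4'-one | COC1=CC2(C=C(OC)C1=O)C[C@@H](C)[C@H](C)[C@@H](O[Si](C)(C)C(C)(C)C)c1cc(OC)c(OC)c(OC)c12 | intermediate
39 | (7R,8S,9R)-9-hydroxy-2,3,3',4,5'-pentamethoxy-7,8-dimethyl-6,7,8,9-tetrahydrospiro[benzo[7]annulene-5,1'-cyclohexa[2,5]dien]-4'-one | COC1=CC2(C=C(OC)C1=O)C[C@@H](C)[C@H](C)[C@@H](O)c1cc(OC)c(OC)c(OC)c12 | intermediate
40 | (7R,8S,9R)-2,3,3',4,5'-pentamethoxy-7,8-dimethyl-4'-oxo-6,7,8,9-tetrahydrospiro[benzo[7]annulene-5,1'-cyclohexa[2,5]dien]-9-yl benzoate | COC1=CC2(C=C(OC)C1=O)C[C@@H](C)[C@H](C)[C@@H](OC(=O)c1ccccc1)c1cc(OC)c(OC)c(OC)c12 | target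

Total step count: 25 (steps 14–15 and step 21 are side branches).
Longest linear sequence: 22 steps (1 to 40 through steps 1–13, 16–20 and 22–25).

Steps most likely to fail

First, step 17. The C–H of the cyclobutenone in 25 is activated twice (α to the four-ring ketone and vinylogously by the enone), so tautomerization to the exocyclic alkylidene isomer may compete with ring opening. The ketene may also dimerize before it closes onto the electron-poor, hindered enone terminus. The fallback keeps the disconnection but carries the ring B carbonyl as a silyl ether through the benzannulation. It sets out from 18, isolated by leaving out the PPTS stage of step 11. Stannylation as in step 13 would give the silyl-protected vinylstannane F1. Coupling with 24 as in step 16 would give the cyclobutenone F2, an unactivated 4-alkenylcyclobutenone. Heating in toluene at 100 °C would give the phenol F3. PPTS in MeOH would cleave the triethylsilyl ether to the benzylic alcohol F4, and MnO2 in CH2Cl2 would oxidize it to 28, where the route is rejoined.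

Second, step 16. Chloride 24 may ionize (loss of chloride to the dialkoxycyclobutenyl cation, then collapse to the methyl semisquarate) before oxidative addition, and 25 may rearrange or tautomerize if transmetalation of the electron-poor stannane is slow. The fallback changes the electrophile class to an allylic ester. It sets out from 23: acetylation (Ac2O, pyridine, DMAP, CH2Cl2, 0 °C) would give the acetate F5. F5 would be coupled with 21 under conditions used for allylic acetates and alkenylstannanes (Pd2(dba)3, LiCl, DMF, rt), returning to the route at 25.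

Third, step 22. Retro-Michael reaction and polymerization of vinyl ketone 34 may outrun formation of the congested quaternary centre next to the ortho-methoxy arene. The fallback installs both arms of ring C as formyl groups and closes the dienone by a double aldol condensation. It sets out from 31: crossed aldol reaction with formaldehyde (aq HCHO, K2CO3, THF/MeOH) would give the hydroxymethyl aldehyde F6. NaBH4 reduction would give the 1,3-diol F7, and Swern oxidation ((COCl)2, DMSO, Et3N, −78 °C) the dialdehyde F8. Condensation of F8 with 32 (piperidinium acetate, toluene, 80 °C) would give the dienone directly, returning to the route at 38 and bypassing 36 and step 23.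

Further compounds
F1 | step 17 | (5R,6S,7R)-tert-butyl{[2,3-dimethyl-5-[(triethylsilyl)oxy]-7-(trimethylstannyl)cyclohept-6-en-1-yl]oxy}dimethylsilane (stannane analogue of 18) | CC[Si](CC)(CC)OC1C[C@@H](C)[C@H](C)[C@@H](O[Si](C)(C)C(C)(C)C)C([Sn](C)(C)C)=C1
F2 | step 17 | 4-{(5R,6S,7R)-7-[(tert-butyldimethylsilyl)oxy]-5,6-dimethyl-3-[(triethylsilyl)oxy]cyclohept-1-en-1-yl}-2,3-dimethoxycyclobut-2-en-1-one | CC[Si](CC)(CC)OC1C[C@@H](C)[C@H](C)[C@@H](O[Si](C)(C)C(C)(C)C)C(C2C(OC)=C(OC)C2=O)=C1
F3 | step 17 | (7R,8S,9R)-9-[(tert-butyldimethylsilyl)oxy]-2,3-dimethoxy-7,8-dimethyl-5-[(triethylsilyl)oxy]-6,7,8,9-tetrahydro-5H-benzo[7]annulen-4-ol | CC[Si](CC)(CC)OC1C[C@@H](C)[C@H](C)[C@@H](O[Si](C)(C)C(C)(C)C)c2cc(OC)c(OC)c(O)c21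
F4 | step 17 | (7R,8S,9R)-9-[(tert-butyldimethylsilyl)oxy]-2,3-dimethoxy-7,8-dimethyl-6,7,8,9-tetrahydro-5H-benzo[7]annulene-4,5-diol | OC1C[C@@H](C)[C@H](C)[C@@H](O[Si](C)(C)C(C)(C)C)c2cc(OC)c(OC)c(O)c21
F5 | step 16 | 2,3-dimethoxy-4-oxocyclobut-2-en-1-yl acetate (racemic) | COC1=C(OC)C(OC(C)=O)C1=O
F6 | step 22 | (7R,8S,9R)-9-[(tert-butyldimethylsilyl)oxy]-5-(hydroxymethyl)-2,3,4-trimethoxy-7,8-dimethyl-6,7,8,9-tetrahydro-5H-benzo[7]annulene-5-carbaldehyde | O=CC1(CO)C[C@@H](C)[C@H](C)[C@@H](O[Si](C)(C)C(C)(C)C)c2cc(OC)c(OC)c(OC)c21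
F7 | step 22 | {(7R,8S,9R)-9-[(tert-butyldimethylsilyl)oxy]-2,3,4-trimethoxy-7,8-dimethyl-6,7,8,9-tetrahydro-5H-benzo[7]annulene-5,5-diyl}dimethanol | OCC1(CO)C[C@@H](C)[C@H](C)[C@@H](O[Si](C)(C)C(C)(C)C)c2cc(OC)c(OC)c(OC)c21
F8 | step 22 | (7R,8S,9R)-9-[(tert-butyldimethylsilyl)oxy]-2,3,4-trimethoxy-7,8-dimethyl-6,7,8,9-tetrahydro-5H-benzo[7]annulene-5,5-dicarbaldehyde | O=CC1(C=O)C[C@@H](C)[C@H](C)[C@@H](O[Si](C)(C)C(C)(C)C)c2cc(OC)c(OC)c(OC)c21
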